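Readings and results were generated by integration for substances that don't exist, noise included.

The slowing of the product was what I looked at first: in the south run the rate fell from 0.0760 /min to 0.0540 /min of the substrate charged.

| flask | substrate | reagent | capture agent | free catalyst | remark | time |
|---|---|---|---|---|---|---|
| north-east | 0.10 M | 0.073 M | 0.010 M | 9.4 mM | run made earlier |  |
| south | 0.10 M | 0.25 M | 0.010 M | 9.4 mM | run made earlier |  |
| south-east | 0.10 M | 0.13 M | 0.010 M | 9.3 mM | run made earlier |  |
| autumn | 0.10 M | 0.400 M | 0.0100 M | 6.0 mM |  | 12 min |
| midnight | 0.10 M | 0.130 M | 0.0100 M | 9.4 mM |  | 12 min |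

| run | time / min | product / % |
|---|---|---|
| north-east | 0.500 | 0.9 |
| north-east | 1.00 | 5.2 |
| north-east | 2.50 | 9.9 |
| north-east | 6.00 | 17.6 |
| south | 0.500 | 1.6 |
| south | 1.00 | 8.5 |
| south | 2.50 | 19.9 |
| south | 6.00 | 38.8 |
| south-east | 1.50 | 11.2 |
| south-east | 3.00 | 16.6 |
| south-east | 5.00 | 25.1 |
| south-east | 6.00 | 27.6 |

(readings scatter by 1 percentage point)

- the flask that ends with the higher amount of product, in percent of the substrate charged, or "neither" when 2 percentage points or less lies between them (autumn / midnight / neither)
- final product, as a percentage of the substrate charged, in autumn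
- final product, as a percentage of the substrate charged, in midnight

- the analysis behind the earlier runs scatters by 1 percentage point, standard deviation

I let the rate fade exponentially, ignored the short lag, and integrated. With Y the fraction of the charge turned into product, and τ the fading time:

Y(t) = Y∞ · (1 − exp(−t/τ)), so Y(2t) = Y(t) · (1 + exp(−t/τ))

Before taking τ, I asked what each input was worth. One standard deviation in the six-minute reading of the south-east run, which has midnight's recipe, moved my midnight figure by 1.4 percentage points. The catalyst scaling moved autumn in proportion. The reagent order mattered for the verdict, because an order of 0.321 put autumn at 41.5 %, inside the margin of midnight. In my reckoning τ moved both flasks by the same factor: at twice the value I was about to take, midnight became 45.9 %.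

My numbers, assuming one τ for both flasks and a rate proportional to catalyst, were:

τ = 7.32 min, the time in which the rate falls by a factor e, so g = exp(−t/τ) = 0.440 over 6.00 min

reagent order n = 0.642

midnight: 27.6 % · (1 + g) = 39.8 %

autumn: 33.5 % · (1 + g) = 48.2 %

So I expected autumn to end higher. The forecast differed, giving 42 % for autumn, 44 % for midnight and neither: “The two flasks are too close to separate.”

The simulation gave 45.2 % in autumn and 38.8 % in midnight, so autumn ended higher.

    substrate + free catalyst → catalyst intermediate A (k = 11.0 /M/s)
    reagent + catalyst intermediate A ⇌ catalyst intermediate B (K = 10.0 /M, k = 42.0 /M/s)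
    catalyst intermediate B → by-product + catalyst intermediate C (k = 0.0760 /s)
    catalyst intermediate A + capture agent → trapped intermediate (k = 3.30 /M/s)
    catalyst intermediate D ⇌ free catalyst + product (K = 0.0690 M, k = 0.0310 /s)
    catalyst intermediate C → catalyst intermediate D (k = 2.60 /s)

With τ = 7.32 min, doubling from the amount at 6.00 min gave 39.6 % in midnight and 41.5 % in autumn. In autumn at 3.73 min, catalyst intermediate D had a forward half-life of 0.37 min, far longer than the 0.27 s of catalyst intermediate C. At 12.0 min, autumn held 70.2 % of its catalyst as trapped intermediate, outside the round, and within the round 19.2 % as catalyst intermediate D, the resting state of the round, and 0.211 % as catalyst intermediate C.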